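## The problem

Grevirobstol B, compound 27, is a 22-membered macrocycle in which two phenolic rings are joined twice: an ether oxygen links C3 of ring A to C1 of ring B, and an unbranched sixteen-carbon chain runs from C1 of ring A to C6 of ring B. Ring A is a 1,3,5-trisubstituted benzene (chain at C1, aryloxy at C3, hydroxyl at C5). Ring B is 1,2,4-trioxygenated (aryloxy at C1, hydroxyls at C2 and C4), and its ether carbon C1 is flanked on both sides, by the C2 oxygen and by the chain at C6. There is no stereocentre and the ring is too large to hold a fixed planar-chiral conformation, so nothing controls anything stereochemically; the task is regiochemistry on two arenes, a hindered diaryl ether and a large-ring closure. The free trioxygenated ring B is electron-rich and easily oxidised to quinones, so the three phenols should travel as methyl ethers and be released last. The ring closure must overcome the entropy of sixteen freely rotating methylenes, which calls for a fast, irreversible bond formation at high dilution. The enabling feature is the 1,3,5 array of ring A: hydroxyl at C5, aryloxy at C3 and alkyl at C1 are what results when the vinylketene from a 3-alkylcyclobutenone combines with an aryloxyacetylene, the ketene carbon becoming C5, the alkyne carbons C4 and C3, and the alkyl-bearing carbon C1. The ether oxygen then arrives already bonded to ring B, so the hindered C1–O bond of ring B never has to be made by aryl–oxygen coupling.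

## Retrosynthesis

**27 to trimethyl ether 26.** Only the three O–methyl bonds are cut. Methyl ethers survive n-BuLi, heating to 110 °C, palladium catalysis and base, and all three fall in one operation; silyl or benzyl ethers would each fail at one of those stages. The forward step asks only that BBr3 cleave alkyl aryl ethers and leave the diaryl ether alone.

**26 to open-chain diaryl ether 24, through alkylborane 25.** The bond cut is the C(sp2)–C(sp3) bond between C6 of ring B and the last chain carbon. Cutting the diaryl ether instead would make ring closure an aryl–oxygen coupling at the doubly flanked C1 of ring B. Cutting in the middle of the chain would need two functionalised arms and a later hydrogenation. The chosen cut leaves the whole chain on ring A, ending in a terminal alkene that is inert until 9-BBN is added, and a chloride on ring B. The forward reaction is an intramolecular B-alkyl Suzuki–Miyaura coupling onto an ortho-aryloxy aryl chloride at high dilution.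

**24 to phenol 23.** One O–methyl bond is cut. Methylating the ring A hydroxyl removes the only acidic proton before hydroboration and costs nothing at the end, since it leaves with the other two methyl groups.

**23 to cyclobutenone 8 and ynol ether 18.** Three bonds of ring A are cut: C4–C5, C2–C3 and C5–C6. The neighbouring cut at the ether oxygen would pair a ring A halide with hindered phenol 13; against it, this one builds ring A and delivers the ether in the same operation. The precursors are a four-membered ring and an alkyne, neither with any regiochemical ambiguity. The forward reaction asks that the vinylketene from 8 add to 18 with its carbonyl carbon on the unsubstituted alkyne carbon, and that the terminal alkene and the aryl chloride stay out of it.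

**18 to dichlorovinyl ether 15, then to phenol 13 and trichloroethylene 14.** The O–C(vinyl) bond and the two C–Cl bonds of the masked alkyne are cut. This two-step ynol ether synthesis starts from the phenol oxygen, so the hindered oxygen of ring B is used as a nucleophile towards a small electrophile, which is easy. The ring B handle is a chloride and not a bromide because it must pass through the n-BuLi step untouched.

**13 to aldehyde 11 and 1-chloro-3,5-dimethoxybenzene 9.** The aryl–oxygen bond is traced to an aryl–formyl bond (Baeyer–Villiger oxidation), and that to an aryl C–H bond (Vilsmeier–Haack formylation). A route through a 4-hydroxybenzaldehyde would give a hydroquinone whose two hydroxyls, of similar acidity, would have to be told apart in a mono-methylation. Here both methoxy groups are present before the oxygen is introduced. The forward formylation must go ortho to chlorine and not between the methoxy groups.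

**8 to 3-ethoxycyclobut-2-en-1-one 5 and alkyl chloride 4.** The bond between C3 of the cyclobutenone and the chain is cut. Addition of Grignard reagent 6 to the vinylogous ester, followed by acid, transposes the carbonyl and gives the 3-alkylcyclobutenone through carbinol 7.

**4 to 11-bromoundec-1-ene 1 and 1-bromo-5-chloropentane 2.** One C(sp3)–C(sp3) bond is cut, C11 plus C5. The two halogens of 2 differ enough in reactivity that the copper-catalysed coupling should stop at the chloride, which then serves as the Grignard precursor.

## Roads not taken

**Alternative 1:** The cut removes one methylene of the tether, the fourth carbon from ring B, by breaking both of its C–C bonds. This leaves an open diaryl ether with a 3-bromopropyl arm on ring B and a 12-bromododecyl arm on ring A, dibromide A2, and tosylmethyl isocyanide A3 as a one-carbon linchpin.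

- Forward step: the anion of A3 is alkylated by one arm of A2, deprotonated again and alkylated intramolecularly by the other. This gives macrocycle A1, carrying tosyl and isocyano groups on one bridge carbon. Both groups must then be excised from A1 to reach 26.
- Merits: ring closure is a substitution at a primary carbon far from either arene, needs no transition metal and is insensitive to arm length.
- Weak points: the method builds neither arene nor ether. A2 presupposes the diaryl ether at the hindered C1 of ring B and two different arms on two rings. Excision of the linchpin groups costs further steps, and the one-step dissolving-metal removal threatens the diaryl ether C–O bond.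
- Comparison: for the macrocyclisation itself this road is probably more dependable than a B-alkyl Suzuki reaction at an ortho-substituted aryl chloride. The chosen plan sets against it an ether bond that comes with the construction of ring A, a chain brought in as one piece, and nothing to remove after ring closure.

**Alternative 2:** The cut opens both arenes at once, at the C1–C2 bond of ring A and the C6–C5 bond of ring B, back to a symmetric bis(3,5,7-triketo ester), A5.

- Forward step: at each end of A5 the C2 methylene condenses on the C7 ketone and the ring aromatises, giving bis(dihydroxybenzoate) A4.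
- Merits: both arenes and the full carbon skeleton arise in one biomimetic operation from a chain assembled in two directions, with no halogen and no palladium. In ring-forming economy this is better than the chosen plan, which builds one arene.
- Weak points: A5 is a polycarbonyl chain open to other closures (C-acylation, pyranone formation). The larger problem is that the difficulty is only moved. A4 is symmetric, whereas the target needs ring A to give up a phenol oxygen and ring B to accept it at the very carbon that carries the ester in A4. That requires either a site-selective oxidative phenol coupling closing a 22-membered ring between several electron-rich positions, or a lengthy differentiation of two identical rings.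
- Comparison: the chosen plan sets against the better ring economy the fact that the diaryl ether and the difference between the rings are built into the fragments from the start.

**Alternative 3:** The cut opens ring B at C1–C6 and C2–C3, back to a ring A aryloxymalonate, dimethyl 2-(3-bromo-5-methoxyphenoxy)propanedioate A7, and a long-chain methyl enone, (3E)-icosa-3,19-dien-2-one A8.

- Forward step: the anion of malonate A7 adds to the β-carbon of enone A8, and the resulting methyl ketone enolate closes onto one ester to give cyclohexanedione A6.
- Merits: this road also avoids the hindered aryl–oxygen coupling, since the oxygen is brought in by an unhindered ring A phenoxide. The later macrocyclisation would use an aryl bromide on ring A with no ortho substituent, a better coupling partner than the ortho-aryloxy chloride of the chosen plan.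
- Weak points: the conjugate addition makes a quaternary, oxygen-bearing carbon next to a branched carbon and is reversible. A6 still needs loss of its ester and a dehydrogenation to become aromatic, and the usual reagents for that (halogens, hot palladium on carbon) attack or isomerise the terminal alkene needed for ring closure. Its two stereocentres are simply destroyed.
- Comparison: the chosen plan sets against the better coupling partner an arene that emerges aromatic from the key step, with no oxidant and fewer steps after it.

Key step: step 7

Assumption: 3-ethoxycyclobut-2-en-1-one 5 is treated as a catalogue compound, like the other starting materials.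

## Route

Step 1
Reactants: 1 11-bromoundec-1-ene; 2 1-bromo-5-chloropentane
Product: 4 16-chlorohexadec-1-ene, via undec-10-enylmagnesium bromide 3 (not isolated)
Conditions: Mg, THF, 40 °C; then 2, Li2CuCl4 (2 mol %), THF, −10 °C → rt
Reagents that add atoms: none
Why: Copper-catalysed sp3–sp3 coupling of a primary Grignard reagent (Kochi coupling); the primary bromide of 2 is displaced far faster than the chloride, so the chain should stop at the C16 chloride, and the terminal alkene is a spectator.

Step 2
Reactants: 4 16-chlorohexadec-1-ene; 5 3-ethoxycyclobut-2-en-1-one
Product: 8 3-(hexadec-15-enyl)cyclobut-2-en-1-one, via hexadec-15-enylmagnesium chloride 6 (not isolated), via 3-ethoxy-1-(hexadec-15-enyl)cyclobut-2-en-1-ol 7 (not isolated)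
Conditions: Mg, BrCH2CH2Br (cat.), THF, reflux; then 5, THF, −78 → 0 °C; then 1 M HCl, 0 °C → rt
Reagents that add atoms: water, O
Why: Primary alkyl chlorides insert magnesium in refluxing THF; 1,2-addition of 6 to the vinylogous ester and acid-mediated loss of ethanol and water from carbinol 7 (Stork–Danheiser-type carbonyl transposition) should give the 3-alkylcyclobutenone, and a competing addition–elimination at C3 would converge on the same product.

Step 3
Reactants: 9 1-chloro-3,5-dimethoxybenzene
Product: 11 2-chloro-4,6-dimethoxybenzaldehyde, via [(2-chloro-4,6-dimethoxyphenyl)methylidene]dimethylammonium chloride 10 (not isolated)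
Conditions: POCl3, DMF, 0 → 90 °C; then ice–water
Reagents that add atoms: N,N-dimethylformamide, CN(C)C=O; water, O
Why: Vilsmeier–Haack formylation; attack at C2 of 9 is ortho to one methoxy group and para to the other and avoids the position flanked by two methoxy groups, as with other 5-substituted 1,3-dimethoxybenzenes; the minor isomer formylated between the methoxy groups would be removed by crystallisation.

Step 4
Reactants: 11 2-chloro-4,6-dimethoxybenzaldehyde
Product: 13 2-chloro-4,6-dimethoxyphenol, via 2-chloro-4,6-dimethoxyphenyl formate 12 (not isolated)
Conditions: mCPBA, CH2Cl2, 0 °C → rt; aq NaHCO3 wash; then K2CO3 (cat.), MeOH, rt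
Reagents that add atoms: 3-chloroperoxybenzoic acid, O=C(OO)c1cccc(Cl)c1
Why: Baeyer–Villiger (Dakin-type) oxidation in which the electron-rich dimethoxyaryl group migrates in preference to hydride, followed by base-catalysed methanolysis of formate 12; both methoxy groups are already in place, so no selective phenol alkylation is needed.

Step 5
Reactants: 13 2-chloro-4,6-dimethoxyphenol; 14 trichloroethylene
Product: 15 1-chloro-2-{[(E)-1,2-dichloroethenyl]oxy}-3,5-dimethoxybenzene
Conditions: K2CO3, DMF, 70 °C
Reagents that add atoms: none
Why: Known O-vinylation of phenoxides by trichloroethylene (elimination–addition), which delivers the (E)-1,2-dichlorovinyl ether; ortho-substituted phenoxides are competent nucleophiles towards so small an electrophile.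

Step 6
Reactants: 15 1-chloro-2-{[(E)-1,2-dichloroethenyl]oxy}-3,5-dimethoxybenzene
Product: 18 1-chloro-2-(ethynyloxy)-3,5-dimethoxybenzene, via 1-chloro-2-[(chloroethynyl)oxy]-3,5-dimethoxybenzene 16 (not isolated), via [(2-chloro-4,6-dimethoxyphenoxy)ethynyl]lithium 17 (not isolated)
Conditions: n-BuLi (2.2 equiv), Et2O, −78 → −40 °C; then MeOH, −78 °C
Reagents that add atoms: none
Why: Standard conversion of a 1,2-dichlorovinyl ether into an ynol ether: dehydrochlorination to chloroalkyne 16, chlorine–lithium exchange to acetylide 17 and protonation; both events are fast at −78 °C, where the aryl chloride should neither exchange nor be ortho-metalated at a competitive rate.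

Step 7
Reactants: 8 3-(hexadec-15-enyl)cyclobut-2-en-1-one; 18 1-chloro-2-(ethynyloxy)-3,5-dimethoxybenzene
Product: 23 3-(2-chloro-4,6-dimethoxyphenoxy)-5-(hexadec-15-enyl)phenol, via 3-methylidenenonadeca-1,18-dien-1-one 19 (not isolated), via 3-(2-chloro-4,6-dimethoxyphenoxy)-4-(octadeca-1,17-dien-2-yl)cyclobut-2-en-1-one 20 (not isolated), via (3E)-3-(2-chloro-4,6-dimethoxyphenoxy)-5-methylidenehenicosa-1,3,20-trien-1-one 21 (not isolated), via 3-(2-chloro-4,6-dimethoxyphenoxy)-5-(hexadec-15-enyl)cyclohexa-2,4-dien-1-one 22 (not isolated)
Conditions: 18 (1.5 equiv), PhMe, 80 °C, then 110 °C, sealed tube, Ar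
Reagents that add atoms: none
Why: Danheiser benzannulation of a cyclobutenone with an ynol ether, the aryl ether 18 being a less electron-rich member of that class than the alkoxy- and siloxyacetylenes normally used. Thermal 4π electrocyclic opening of 8 is reversible and gives vinylketene 19. Ketene 19 adds [2+2] across the triple bond of 18, its electrophilic carbonyl carbon bonding to the unsubstituted, nucleophilic alkyne carbon and its α-carbon to the oxygen-bearing carbon, which gives 4-vinylcyclobutenone 20. A second 4π opening of 20 gives dienylketene 21; only the (3E) isomer can close, and the other returns to 20 because the opening is reversible. Ring A, a six-membered carbocycle, closes by thermal disrotatory 6π electrocyclisation of 21 between the ketene carbon and the terminal methylene, and dienone 22 tautomerises to phenol 23. No stereocentre survives, since the single one in 20 is erased when the four-membered ring opens. The regioselectivity needed (aryloxy meta to the new hydroxyl) is secured by the donor polarisation of the ynol ether matched to the ketene carbonyl carbon, and the chemoselectivity by the inertness of the unactivated terminal alkene and the aryl chloride towards a ketene, an excess of 18 limiting ketene dimerisation.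

Step 8
Reactants: 23 3-(2-chloro-4,6-dimethoxyphenoxy)-5-(hexadec-15-enyl)phenol
Product: 24 1-chloro-2-[3-(hexadec-15-enyl)-5-methoxyphenoxy]-3,5-dimethoxybenzene
Conditions: MeI, K2CO3, acetone, reflux
Reagents that add atoms: iodomethane, CI
Why: Williamson O-methylation of the only free phenol; it removes the acidic O–H before hydroboration and makes all three oxygens alike for the final deprotection.

Step 9
Reactants: 24 1-chloro-2-[3-(hexadec-15-enyl)-5-methoxyphenoxy]-3,5-dimethoxybenzene
Product: 26 tri-O-methylgrevirobstol B (1^4,1^6,3^5-trimethoxy-2-oxa-1(1,2),3(1,3)-dibenzenacyclononadecaphane), via 9-{16-[3-(2-chloro-4,6-dimethoxyphenoxy)-5-methoxyphenyl]hexadecyl}-9-borabicyclo[3.3.1]nonane 25 (not isolated)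
Conditions: 9-BBN, THF, 0 °C → rt; then slow addition to Pd(OAc)2 (10 mol %), SPhos (20 mol %), K3PO4, THF/H2O, 65 °C, 2 mM
Reagents that add atoms: none
Why: Anti-Markovnikov hydroboration of the terminal alkene by 9-BBN, then intramolecular B-alkyl Suzuki–Miyaura coupling at high dilution; the electron-rich biarylphosphine SPhos allows oxidative addition of zerovalent palladium into the aryl chloride and fast reductive elimination, and B-alkyl Suzuki macrocyclisation onto aryl halides is an established way to close large rings.

Step 10
Reactants: 26 tri-O-methylgrevirobstol B
Product: 27 grevirobstol B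
Conditions: BBr3 (6 equiv), CH2Cl2, −78 °C → rt; then H2O
Reagents that add atoms: none
Why: Lewis acid-mediated cleavage of aryl methyl ethers; the diaryl ether and the saturated chain are inert to BBr3, and nothing else in the molecule is acid-sensitive.

## Compound list

1 | 11-bromoundec-1-ene | C=CCCCCCCCCCBr | starting material
2 | 1-bromo-5-chloropentane | BrCCCCCCl | starting material
3 | undec-10-enylmagnesium bromide (not isolated) | C=CCCCCCCCCC[Mg]Br | intermediate
4 | 16-chlorohexadec-1-ene | C=CCCCCCCCCCCCCCCCl | intermediate
5 | 3-ethoxycyclobut-2-en-1-one | CCOC1=CC(=O)C1 | starting material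
6 | hexadec-15-enylmagnesium chloride (not isolated) | C=CCCCCCCCCCCCCCC[Mg]Cl | intermediate
7 | 3-ethoxy-1-(hexadec-15-enyl)cyclobut-2-en-1-ol (racemic, not isolated) | CCOC1=CC(O)(CCCCCCCCCCCCCCC=C)C1 | intermediate
8 | 3-(hexadec-15-enyl)cyclobut-2-en-1-one | O=C1C=C(CCCCCCCCCCCCCCC=C)C1 | intermediate
9 | 1-chloro-3,5-dimethoxybenzene | COc1cc(Cl)cc(OC)c1 | starting material
10 | [(2-chloro-4,6-dimethoxyphenyl)methylidene]dimethylammonium chloride (not isolated) | C[N+](C)=Cc1c(Cl)cc(OC)cc1OC.[Cl-] | intermediate
11 | 2-chloro-4,6-dimethoxybenzaldehyde | O=Cc1c(Cl)cc(OC)cc1OC | intermediate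
12 | 2-chloro-4,6-dimethoxyphenyl formate (not isolated) | O=COc1c(Cl)cc(OC)cc1OC | intermediate
13 | 2-chloro-4,6-dimethoxyphenol | Oc1c(Cl)cc(OC)cc1OC | intermediate
14 | trichloroethylene | ClC=C(Cl)Cl | starting material
15 | 1-chloro-2-{[(E)-1,2-dichloroethenyl]oxy}-3,5-dimethoxybenzene | Cl/C=C(/Cl)Oc1c(Cl)cc(OC)cc1OC | intermediate
16 | 1-chloro-2-[(chloroethynyl)oxy]-3,5-dimethoxybenzene (not isolated) | ClC#COc1c(Cl)cc(OC)cc1OC | intermediate
17 | [(2-chloro-4,6-dimethoxyphenoxy)ethynyl]lithium (not isolated) | [Li]C#COc1c(Cl)cc(OC)cc1OC | intermediate
18 | 1-chloro-2-(ethynyloxy)-3,5-dimethoxybenzene | C#COc1c(Cl)cc(OC)cc1OC | intermediate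
19 | 3-methylidenenonadeca-1,18-dien-1-one (vinylketene, not isolated) | O=C=CC(=C)CCCCCCCCCCCCCCC=C | intermediate
20 | 3-(2-chloro-4,6-dimethoxyphenoxy)-4-(octadeca-1,17-dien-2-yl)cyclobut-2-en-1-one (racemic, not isolated) | O=C1C=C(Oc2c(Cl)cc(OC)cc2OC)C1C(=C)CCCCCCCCCCCCCCC=C | intermediate
21 | (3E)-3-(2-chloro-4,6-dimethoxyphenoxy)-5-methylidenehenicosa-1,3,20-trien-1-one (dienylketene, not isolated) | O=C=C/C(Oc1c(Cl)cc(OC)cc1OC)=C\C(=C)CCCCCCCCCCCCCCC=C | intermediate
22 | 3-(2-chloro-4,6-dimethoxyphenoxy)-5-(hexadec-15-enyl)cyclohexa-2,4-dien-1-one (not isolated) | O=C1C=C(Oc2c(Cl)cc(OC)cc2OC)C=C(CCCCCCCCCCCCCCC=C)C1 | intermediate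
23 | 3-(2-chloro-4,6-dimethoxyphenoxy)-5-(hexadec-15-enyl)phenol | Oc1cc(CCCCCCCCCCCCCCC=C)cc(Oc2c(Cl)cc(OC)cc2OC)c1 | intermediate
24 | 1-chloro-2-[3-(hexadec-15-enyl)-5-methoxyphenoxy]-3,5-dimethoxybenzene | COc1cc(CCCCCCCCCCCCCCC=C)cc(Oc2c(Cl)cc(OC)cc2OC)c1 | intermediate
25 | 9-{16-[3-(2-chloro-4,6-dimethoxyphenoxy)-5-methoxyphenyl]hexadecyl}-9-borabicyclo[3.3.1]nonane (not isolated) | COc1cc(CCCCCCCCCCCCCCCCB2C3CCCC2CCC3)cc(Oc2c(Cl)cc(OC)cc2OC)c1 | intermediate
26 | tri-O-methylgrevirobstol B (1^4,1^6,3^5-trimethoxy-2-oxa-1(1,2),3(1,3)-dibenzenacyclononadecaphane; 22-membered ring, methoxy at C5 of ring A and at C2 and C4 of ring B) | COc1cc2cc(c1)Oc1c(OC)cc(OC)cc1CCCCCCCCCCCCCCCC2 | intermediate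
27 | grevirobstol B (2-oxa-1(1,2),3(1,3)-dibenzenacyclononadecaphane-1^4,1^6,3^5-triol) | Oc1cc2cc(c1)Oc1c(O)cc(O)cc1CCCCCCCCCCCCCCCC2 | target

## Step count and risks

Total: 10 steps. Longest linear sequence: 8 steps (9 → 11 → 13 → 15 → 18 → 23 → 24 → 26 → 27). The chain branch (1 → 4 → 8) has 2 steps and joins at step 7.

**Step 7 (key step).** The aryl ynol ether is a weaker ketenophile than alkoxy- or siloxyacetylenes and may oligomerise on heating before it intercepts the vinylketene. The ketene would then dimerise, or acylate the product phenol; the latter loss could be undone by basic methanolysis of the crude product. The fallback gives up the ring construction and forms the ether directly, setting out from chloride 4 and phenol 13. Grignard reagent 6, made from 4 as in step 2, would be transmetalated with ZnCl2 to hexadec-15-enylzinc chloride F1. Organozinc F1 would be coupled at the carbon–iodine bond of commercial 1-bromo-3-iodo-5-methoxybenzene (Negishi coupling, PdCl2(dppf), THF, rt) to give 1-bromo-3-(hexadec-15-enyl)-5-methoxybenzene F2. An Ullmann-type ether synthesis between bromide F2 and phenol 13 (CuI, picolinic acid, K3PO4, DMSO, 90 °C) would then give methyl ether 24 directly, and the route resumes at step 9. The price is the hindered aryl–oxygen coupling that the main plan avoids.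

**Step 9.** Oxidative addition into the electron-rich, ortho-substituted carbon–chlorine bond may be slow enough that β-hydride elimination or protodeboronation of the alkylborane, and intermolecular coupling to oligomers, outrun ring closure. The fallback moves the ring-closing event to olefin metathesis, setting out from 24. Intermolecular Suzuki–Miyaura vinylation of the chloride (potassium vinyltrifluoroborate, Pd(OAc)2, SPhos, K2CO3, dioxane/H2O, 90 °C) would give 1-ethenyl-2-[3-(hexadec-15-enyl)-5-methoxyphenoxy]-3,5-dimethoxybenzene F3. Ring-closing metathesis of diene F3 (second-generation Grubbs catalyst, CH2Cl2, 40 °C, high dilution) would expel ethene and give the macrocyclic alkene 1^4,1^6,3^5-trimethoxy-2-oxa-1(1,2),3(1,3)-dibenzenacyclononadecaphan-18-ene F4, expected as a mixture of alkene isomers, with exactly sixteen carbons between the rings. Hydrogenation of alkene F4 (H2, Pd/C, EtOAc) would give 26, where the route resumes at step 10.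

**Step 6.** The terminal ynol ether may be lost during isolation by hydration to the aryl acetate or by oligomerisation on concentration. Warming above −40 °C would also invite ortho-metalation next to chlorine. The fallback caps the alkyne, setting out from 15. Acetylide 17 would be trapped in the flask with Me3SiCl to give [(2-chloro-4,6-dimethoxyphenoxy)ethynyl]trimethylsilane F5, a more robust internal ynol ether. Benzannulation of silylalkyne F5 with 8 under the conditions of step 7 would give 3-(2-chloro-4,6-dimethoxyphenoxy)-5-(hexadec-15-enyl)-2-(trimethylsilyl)phenol F6, with the silyl group on the carbon between the two oxygens. Ipso-protodesilylation of arylsilane F6 (CF3CO2H, CH2Cl2, 0 °C) would give 23, where the route resumes at step 8.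

## Further compounds

F1 | step 7 | hexadec-15-enylzinc chloride | C=CCCCCCCCCCCCCCC[Zn]Cl
F2 | step 7 | 1-bromo-3-(hexadec-15-enyl)-5-methoxybenzene | COc1cc(Br)cc(CCCCCCCCCCCCCCC=C)c1
F3 | step 9 | 1-ethenyl-2-[3-(hexadec-15-enyl)-5-methoxyphenoxy]-3,5-dimethoxybenzene | COc1cc(CCCCCCCCCCCCCCC=C)cc(Oc2c(C=C)cc(OC)cc2OC)c1
F4 | step 9 | 1^4,1^6,3^5-trimethoxy-2-oxa-1(1,2),3(1,3)-dibenzenacyclononadecaphan-18-ene, the macrocyclic alkene corresponding to 26 with a double bond between the two chain carbons nearest ring B (mixture of alkene isomers) | COc1cc2cc(c1)Oc1c(OC)cc(OC)cc1C=CCCCCCCCCCCCCCC2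
F5 | step 6 | [(2-chloro-4,6-dimethoxyphenoxy)ethynyl]trimethylsilane | C[Si](C)(C)C#COc1c(Cl)cc(OC)cc1OC
F6 | step 6 | 3-(2-chloro-4,6-dimethoxyphenoxy)-5-(hexadec-15-enyl)-2-(trimethylsilyl)phenol | Oc1cc(CCCCCCCCCCCCCCC=C)cc(Oc2c(Cl)cc(OC)cc2OC)c1[Si](C)(C)C
A1 | alternative 1 | macrocycle 26 carrying isocyano and 4-methylbenzenesulfonyl groups on the fourth chain carbon from ring B | COc1cc2cc(c1)Oc1c(OC)cc(OC)cc1CCCC(S(=O)(=O)c1ccc(C)cc1)([N+]#[C-])CCCCCCCCCCCC2
A2 | alternative 1 | 1-(12-bromododecyl)-3-[2-(3-bromopropyl)-4,6-dimethoxyphenoxy]-5-methoxybenzene | COc1cc(CCCCCCCCCCCCBr)cc(Oc2c(OC)cc(OC)cc2CCCBr)c1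
A3 | alternative 1 | tosylmethyl isocyanide | Cc1ccc(cc1)S(=O)(=O)C[N+]#[C-]
A4 | alternative 2 | dimethyl 6,6'-(hexadecane-1,16-diyl)bis(2,4-dihydroxybenzoate) | COC(=O)c1c(O)cc(O)cc1CCCCCCCCCCCCCCCCc1cc(O)cc(O)c1C(=O)OC
A5 | alternative 2 | dimethyl 3,5,7,24,26,28-hexaoxotriacontanedioate | COC(=O)CC(=O)CC(=O)CC(=O)CCCCCCCCCCCCCCCCC(=O)CC(=O)CC(=O)CC(=O)OC
A6 | alternative 3 | methyl 1-(3-bromo-5-methoxyphenoxy)-6-(hexadec-15-enyl)-2,4-dioxocyclohexane-1-carboxylate (racemic, mixture of diastereomers) | COC(=O)C1(Oc2cc(OC)cc(Br)c2)C(=O)CC(=O)CC1CCCCCCCCCCCCCCC=C
A7 | alternative 3 | dimethyl 2-(3-bromo-5-methoxyphenoxy)propanedioate | COC(=O)C(Oc1cc(OC)cc(Br)c1)C(=O)OC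
A8 | alternative 3 | (3E)-icosa-3,19-dien-2-one | CC(=O)/C=C/CCCCCCCCCCCCCCC=C
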